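**Retrosynthetic overview**

1. The target is traced back, through late redox and deprotection steps only, to a tetracycle whose ring A is a C1=C2 cyclohexene with an ether oxygen on C3, Me/CO2Me on C4, C7 as CH2OSi and C12 as a ketal.
2. Key disconnection: C3–C4 and C5–C10, by an intramolecular Diels–Alder reaction of a diene that is released in the same operation by 4π-opening of a cyclobutene. Ring A grows from the four-membered ring C10–C1=C2–C3 by insertion of C4 and C5, and ring B closes at the same time as the tether ring.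
3. Enabling feature: the strained C3–C10 σ-bond of that cyclobutene, with the C3 ether oxygen trans to C9 (both rotate outward, giving the E,E-diene with C20 inside), held through C9–C8–C6 next to the (Z)-configured C4=C5 2-methylenoate.
4. The cyclobutene comes from a C9 propanamide (keteniminium/acetylene [2+2], oxa-Michael addition, enol triflate reduction); C9–C10 comes from an exo-face Michael addition to the C/D enone; the C8 side chain comes from homologation, hydroxymethylation (C7) and Z-selective olefination (C4, C18, C19).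
5. Ring order: C (asymmetric Diels–Alder, sets C8), then D (gold-catalysed Conia-ene cyclisation, sets C13), then the cyclobutene, then A and B together in the key step.

Key step: step 17

Numbering and assumption: gibberellane numbering of the target is used for all intermediates (ring A = C1–C5, C10; ring B = C5, C6, C8, C9, C10; ring C = C8, C9, C11–C14; ring D = C8, C13–C16; C17 = exocyclic CH2, C18/C19 = methyl/carboxyl on C4, C20 = methyl on C10, C7 = carboxyl on C6); the catalyst enantiomer in step 2 is chosen to deliver 5; the absolute sense of the other catalyst-controlled step (9) is taken from the usual model for its catalyst, and the enantiomeric catalyst would be used if the opposite sense were found.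

**Route**

Step 1
Reactants: 1 pent-4-ynal; 2 formaldehyde (37% aqueous solution)
Product: 3 2-methylidenepent-4-ynal
Conditions: pyrrolidine (10 mol %), EtCO2H (10 mol %), i-PrOH, 45 °C
Reagents that add atoms: none
Why: Amine-catalysed Mannich condensation and elimination (organocatalytic α-methylenation of an aldehyde) should give the α-substituted acrolein; no stereocentre is formed.

Step 2
Reactants: 3 2-methylidenepent-4-ynal; 4 (E)-1-(dimethylamino)-3-(tert-butyldimethylsilyloxy)buta-1,3-diene
Product: 5 (1R,2R)-4-(tert-butyldimethylsilyloxy)-2-(dimethylamino)-1-(prop-2-yn-1-yl)cyclohex-3-ene-1-carbaldehyde (ring carbon 1 is the later C8, CHO is C6, NMe2 cis to CHO)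
Conditions: [trans-N,N′-bis(3,5-di-tert-butylsalicylidene)cyclohexane-1,2-diaminato]chromium hexafluoroantimonate (5 mol %, enantiomer as required for the C8 configuration), 4 Å molecular sieves, CH2Cl2, −40 °C
Reagents that add atoms: none
Why: Catalytic asymmetric Diels–Alder reaction of an α-substituted acrolein with a 1-amino-3-silyloxydiene: the salen–chromium Lewis acid binds the aldehyde and exposes one enantioface, which sets the quaternary C8, while the amino group fixes the regiochemistry and endo addition puts NMe2 cis to CHO.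

Step 3
Reactants: 5 Diels–Alder adduct
Product: 6 enol ether, the ring of 5 with CH=CH–OMe in place of CHO (E/Z mixture)
Conditions: Ph3P(CH2OMe)Cl, KN(SiMe3)2, THF, 0 °C; then 5, −78 → 0 °C
Reagents that add atoms: (methoxymethyl)triphenylphosphonium chloride, SMILES: COC[P+](c1ccccc1)(c1ccccc1)c1ccccc1.[Cl-]
Why: Wittig methoxymethylenation of the non-enolisable neopentyl aldehyde should add C5 as an enol ether without touching the silyl enol ether or the amine; the C=C geometry is irrelevant.

Step 4
Reactants: 6 enol ether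
Product: 7 (S)-4-(2,2-dimethoxyethyl)-4-(prop-2-yn-1-yl)cyclohex-2-en-1-one
Conditions: HCl (1.25 M in MeOH, 1.5 equiv), 0 → 23 °C; NaHCO3 quench
Reagents that add atoms: methanol, SMILES: CO
Why: Acidic methanol should turn the methyl enol ether into the dimethyl acetal (acetalisation), cleave the silyl enol ether and expel dimethylamine from the resulting β-amino ketone (E1cB), which unmasks the 4,4-disubstituted cyclohexenone and leaves C8 untouched.

Step 5
Reactants: 7 enone acetal
Product: 8 tert-butyl{[4-(2,2-dimethoxyethyl)-4-(prop-2-yn-1-yl)cyclohexa-1,5-dien-1-yl]oxy}dimethylsilane (C8 unchanged)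
Conditions: TBSOTf, Et3N, CH2Cl2, −78 °C
Reagents that add atoms: tert-butyldimethylsilyl trifluoromethanesulfonate, SMILES: CC(C)(C)[Si](C)(C)OS(=O)(=O)C(F)(F)F
Why: Soft enolisation can only remove an α′-hydrogen at C13 because the γ-carbon C8 is quaternary, so the cross-conjugated 2-silyloxydiene should form; at −78 °C the bulky silyl triflate should leave the acetal alone.

Step 6
Reactants: 8 silyl dienol ether
Product: 9 C/D enone, 5-(2,2-dimethoxyethyl)-7-methylidenebicyclo[3.2.1]oct-3-en-2-one (C12 ketone, C9=C11, C16=C17; C8 and C13 as in the target)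
Conditions: Ph3PAuCl (5 mol %), AgBF4 (5 mol %), toluene/MeOH (10:1), 23 °C
Reagents that add atoms: none
Why: Monovalent gold activates the alkyne for 5-exo-dig attack by the silyl enol ether carbon C13 (Conia-ene-type carbocyclisation) and protodeauration gives the exocyclic methylene; the propargyl arm on C8 can reach C13 from one face only, so the bridgehead C13 is set by C8.

Step 7
Reactants: 9 C/D enone; 10 N,N-dimethylpropanamide
Product: 12 keto amide carrying CH(CH3)CONMe2 on C9 (H9 cis to the C15–C16 bridge; both C10 epimers), via lithium enolate of amide 11 (not isolated)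
Conditions: 10, LiN(i-Pr)2, THF, −78 °C; then 9, −78 → −30 °C; aqueous NH4Cl
Reagents that add atoms: none
Why: Michael addition of the amide enolate to the bicyclic enone should occur at C9 from the exo face, syn to the one-carbon bridge C14 and anti to the C15–C16 bridge, which places H9 cis to C15 as in the target; the C10 epimer mixture is erased in step 13.

Step 8
Reactants: 12 keto amide acetal
Product: 13 C5 aldehyde (C8–CH2–CHO)
Conditions: PPTS (0.2 equiv), acetone/H2O (10:1), 50 °C
Reagents that add atoms: water, SMILES: O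
Why: Mild acid-catalysed acetal hydrolysis should free the aldehyde without affecting the amide, the ketone or the exocyclic alkene.

Step 9
Reactants: 13 C5 aldehyde; 2 formaldehyde (37% aqueous solution)
Product: 14 (6S)-hydroxymethyl aldehyde, C8–CH(CH2OH)–CHO
Conditions: (R)-2-[diphenyl(trimethylsilyloxy)methyl]pyrrolidine (10 mol %), pH 7 phosphate buffer, toluene, 23 °C
Reagents that add atoms: none
Why: Enamine catalysis (organocatalytic cross-aldol with formaldehyde, α-hydroxymethylation) should add C7 to C6; the bulky group of the catalyst shields one face of the (E)-enamine, so the C6 configuration is reagent-controlled.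

Step 10
Reactants: 14 hydroxymethyl aldehyde
Product: 15 silyl ether, C8–CH(CH2OTBS)–CHO
Conditions: TBSCl, imidazole, CH2Cl2, 0 °C (crude 14 used at once)
Reagents that add atoms: tert-butyldimethylsilyl chloride, SMILES: CC(C)(C)[Si](C)(C)Cl
Why: Silylation of the primary alcohol under nearly neutral conditions should block dehydration of the β-hydroxy aldehyde and keep C6 intact.

Step 11
Reactants: 15 silyloxy aldehyde
Product: 16 (Z)-enoate, C8–CH(CH2OTBS)–CH=C(CH3)CO2CH3 with CO2CH3 cis to C6
Conditions: (CF3CH2O)2P(O)CH(CH3)CO2CH3, KN(SiMe3)2, 18-crown-6, THF, −78 °C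
Reagents that add atoms: methyl 2-[bis(2,2,2-trifluoroethoxy)phosphoryl]propanoate, SMILES: COC(=O)C(C)P(=O)(OCC(F)(F)F)OCC(F)(F)F
Why: Still–Gennari olefination with the electron-poor phosphonate should give the kinetic Z-trisubstituted enoate (C4, C18, C19 introduced) and reacts with the aldehyde far faster than with the C12 ketone.

Step 12
Reactants: 16 keto enoate
Product: 17 C12 ethylene ketal of 16
Conditions: Me3SiOCH2CH2OSiMe3, Me3SiOTf (5 mol %), CH2Cl2, −78 → −20 °C
Reagents that add atoms: 1,2-bis(trimethylsilyloxy)ethane, SMILES: C[Si](C)(C)OCCO[Si](C)(C)C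
Why: Aprotic ketalisation with the bis-silyl glycol should protect the only ketone and tolerate the silyl ether, the enoate and the exocyclic alkene.

Step 13
Reactants: 17 ketal amide
Product: 20 cyclobutenone with C10 as the quaternary ring carbon (C10(CH3)(C9)–CH=CH–C=O; both C10 epimers), via keteniminium triflate 18 (not isolated), via cyclobuteniminium triflate 19 (not isolated)
Conditions: Tf2O (1.1 equiv), 2,4,6-collidine, CH2Cl2, −78 → 0 °C; HC≡CH (1 atm), 0 → 23 °C; then aqueous NaHCO3
Reagents that add atoms: acetylene, SMILES: C#C; water, SMILES: O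
Why: Electrophilic activation of the tertiary amide gives keteniminium ion 18, whose [2+2] cycloaddition with acetylene gives 19 and, on hydrolysis, the 4,4-disubstituted cyclobutenone (keteniminium–alkyne [2+2] cycloaddition); the amide oxygen is much more nucleophilic than the ketal, ester or silyl ether, and C10 may form as either epimer because it becomes trigonal again in step 17.

Step 14
Reactants: 20 cyclobutenone
Product: 21 3-(4-methoxybenzyloxy)cyclobutanone, PMBO on C3 trans to C9 and cis to C20
Conditions: 4-MeOC6H4CH2OH (3 equiv), DBU (10 mol %), CH2Cl2, 0 °C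
Reagents that add atoms: 4-methoxybenzyl alcohol, SMILES: COc1ccc(CO)cc1
Why: Oxa-Michael addition to the strained, strongly electrophilic cyclobutenone should put the alkoxy group on C3 from the face opposite the larger C10 substituent (C9 with the bicycle), in both C10 epimers; this trans arrangement is also the more stable one if the addition equilibrates.

Step 15
Reactants: 21 alkoxycyclobutanone
Product: 22 cyclobutenyl triflate, C1(OTf)=C2
Conditions: KN(SiMe3)2, THF, −78 °C; then N-(5-chloropyridin-2-yl)bis(trifluoromethanesulfonyl)imide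
Reagents that add atoms: N-(5-chloropyridin-2-yl)bis(trifluoromethanesulfonyl)imide, SMILES: O=S(=O)(N(c1ccc(Cl)cn1)S(=O)(=O)C(F)(F)F)C(F)(F)F
Why: Kinetic enolisation is possible only toward C2 because C10 is quaternary, and O-triflation at −78 °C should outrun loss of the β-alkoxide.

Step 16
Reactants: 22 cyclobutenyl triflate
Product: 23 trans-3-(4-methoxybenzyloxy)-4-methylcyclobutene attached to C9 through C10 (kept cold, used at once)
Conditions: Pd(PPh3)4 (5 mol %), LiCl, Bu3SnH, THF, 23 °C
Reagents that add atoms: none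
Why: Oxidative addition of the vinyl triflate to zerovalent palladium, hydride transfer from tin and reductive elimination (catalytic triflate reduction) should give the cyclobutene at room temperature, below the onset of ring opening.

Step 17
Reactants: 23 cyclobutene
Product: 25 tetracycle with ring A as C1=C2 cyclohexene, 3β-OPMB, 4β-CH3, 4α-CO2CH3, 5β-H, 10α-CH3, 6β-CH2OTBS and C12 ketal, via alkoxydiene 24 (not isolated)
Conditions: toluene (0.01 M), 2,6-di-tert-butyl-4-methylphenol (5 mol %), solid K2CO3, sealed tube, 70 °C then 150 °C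
Reagents that add atoms: none
Why: Heating first opens the cyclobutene by thermal conrotatory 4π-electrocyclic cleavage of the C3–C10 bond, the C3 ether oxygen rotating outward and thereby driving the trans-disposed C9 outward and C20 inward, to give the (1E,3E)-1-alkoxydiene 24, which then undergoes a concerted suprafacial intramolecular [4+2] cycloaddition with the (Z)-2-methylenoate (new bonds C3–C4 and C5–C10). The closest known reaction type is the cyclobutene (or benzocyclobutene) ring opening–intramolecular Diels–Alder cascade, together with intramolecular Diels–Alder closure of gibberellin rings A and B on a preformed bicyclo[3.2.1]octane. Ring A closes as the cycloadduct ring itself, its atoms C10, C1, C2 and C3 being the former four-membered ring now enlarged by C4 and C5, and ring B closes in the fused (type 1) mode as the five-membered ring spanned by the three-atom tether C6–C8–C9. C3 and C10 follow from the diene geometry (oxygen and C9 both outside, hence cis on ring A), C4 follows from the Z-geometry of the dienophile (CO2CH3 cis to C6, hence α), and C5 follows from the tether-exo transition state that gives the trans ring fusion, while the absolute sense is relayed from C8, C9 and C6 because the diene reacts on the face that keeps its C1–C3 arm away from C11 and leaves only the inside methyl C20 against it. The selectivity needed is tether-exo addition on that face; the substrate favours it through the α-methyl group of the dienophile, which like that of a methacrylate prefers the endo position and so sends the ester, and with it the cis-disposed tether, exo, and through the C6 CH2OTBS group, which can lie pseudo-equatorial on the forming five-membered ring in this arrangement.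

Step 18
Reactants: 25 tetracyclic PMB ether
Product: 26 allylic alcohol (3β-OH, C1=C2)
Conditions: DDQ, CH2Cl2/pH 7 buffer (10:1), 0 °C
Reagents that add atoms: none
Why: Oxidative cleavage of the 4-methoxybenzyl ether (hydride abstraction by DDQ, hydrolysis of the oxocarbenium ion) should free the C3 alcohol and spare the silyl ether, the ketal and both alkenes.

Step 19
Reactants: 26 allylic alcohol
Product: 27 enone (C3=O conjugated with C1=C2)
Conditions: Dess–Martin periodinane, NaHCO3, CH2Cl2, 23 °C
Reagents that add atoms: none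
Why: Dess–Martin oxidation of the allylic alcohol makes the ring A alkene the only conjugate acceptor in the molecule, which is what allows its selective removal next to the 16-methylene.

Step 20
Reactants: 27 enone
Product: 28 saturated 3-ketone (quaternary β-keto ester at C4)
Conditions: [(Ph3P)CuH]6 (0.5 equiv), H2O (5 equiv), benzene, 23 °C
Reagents that add atoms: none
Why: Conjugate reduction by the phosphine-stabilised copper hydride (hydride to C1, protonation at C2) should saturate ring A chemoselectively, since isolated 1,1-disubstituted alkenes, esters and ketals are inert to this reagent.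

Step 21
Reactants: 28 silyl ether
Product: 29 primary alcohol (C7–OH)
Conditions: Bu4NF, THF, 0 → 23 °C
Reagents that add atoms: none
Why: Fluoride-induced desilylation should free C7–OH; the quaternary β-keto ester cannot epimerise.

Step 22
Reactants: 29 primary alcohol
Product: 31 C7 carboxylic acid (C3 ketone, C19 methyl ester, C12 ketal), via C7 aldehyde 30 (not isolated)
Conditions: TEMPO (0.2 equiv), PhI(OAc)2 (2.5 equiv), MeCN/pH 7 buffer (1:1), 23 °C
Reagents that add atoms: water, SMILES: O
Why: Oxoammonium (TEMPO) oxidation with PhI(OAc)2 as terminal oxidant should take the primary alcohol through aldehyde 30 and its hydrate to the acid; C6, now epimerisable, already carries C7 trans to C4, which is expected to be the more stable arrangement.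

Step 23
Reactants: 31 keto acid
Product: 32 3β-hydroxy acid (C19 methyl ester, C12 ketal)
Conditions: K[B(s-Bu)3H] (3 equiv), THF, −78 °C; aqueous NH4Cl
Reagents that add atoms: none
Why: The bulky borohydride should avoid the axial path past the C1 and C5 axial hydrogens and deliver hydride along the equatorial trajectory, giving the axial 3β-alcohol cis to C18, as in reductions of 4,4-disubstituted 3-oxo terpenoids; the carboxylate and the hindered ester are not reduced.

Step 24
Reactants: 32 hydroxy acid methyl ester
Product: 34 target, CNP0197851.1, via diacid ketal 33 (not isolated)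
Conditions: NaSEt (10 equiv), DMF, 80 °C; then 1 M HCl, THF, 23 °C
Reagents that add atoms: water, SMILES: O
Why: SN2 demethylation of the hindered axial C19 methyl ester by thiolate at the methyl carbon, followed by acid hydrolysis of the dioxolane, should give the target without touching the C3 alcohol or the 16-methylene.

**Compound list**

1 | pent-4-ynal | C#CCCC=O | starting material
2 | formaldehyde | C=O | starting material
3 | 2-methylidenepent-4-ynal | C#CCC(=C)C=O | intermediate
4 | (E)-1-(dimethylamino)-3-(tert-butyldimethylsilyloxy)buta-1,3-diene | CN(C)/C=C/C(=C)O[Si](C)(C)C(C)(C)C | starting material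
5 | (1R,2R)-4-(tert-butyldimethylsilyloxy)-2-(dimethylamino)-1-(prop-2-yn-1-yl)cyclohex-3-ene-1-carbaldehyde | C#CC[C@]1(C=O)CCC(O[Si](C)(C)C(C)(C)C)=C[C@H]1N(C)C | intermediate
6 | enol ether: ring of 5 with 1-(2-methoxyethenyl) in place of CHO (E/Z mixture) | C#CC[C@]1(C=COC)CCC(O[Si](C)(C)C(C)(C)C)=C[C@H]1N(C)C | intermediate
7 | (S)-4-(2,2-dimethoxyethyl)-4-(prop-2-yn-1-yl)cyclohex-2-en-1-one | C#CC[C@]1(CC(OC)OC)CCC(=O)C=C1 | intermediate
8 | tert-butyl{[4-(2,2-dimethoxyethyl)-4-(prop-2-yn-1-yl)cyclohexa-1,5-dien-1-yl]oxy}dimethylsilane | C#CC[C@]1(CC(OC)OC)CC=C(O[Si](C)(C)C(C)(C)C)C=C1 | intermediate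
9 | C/D enone: 5-(2,2-dimethoxyethyl)-7-methylidenebicyclo[3.2.1]oct-3-en-2-one (C8, C13 as in the target) | C=C1C[C@]2(CC(OC)OC)C[C@H]1C(=O)C=C2 | intermediate
10 | N,N-dimethylpropanamide | CCC(=O)N(C)C | starting material
11 | lithium enolate of N,N-dimethylpropanamide (not isolated) | C/C=C(\[O-])N(C)C.[Li+] | intermediate
12 | keto amide: C9 adduct of 9 carrying CH(CH3)CONMe2 (H9 cis to C15; C10 epimers) | C=C1C[C@]2(CC(OC)OC)C[C@H]1C(=O)C[C@H]2C(C)C(=O)N(C)C | intermediate
13 | C5 aldehyde (C8–CH2–CHO) | C=C1C[C@]2(CC=O)C[C@H]1C(=O)C[C@H]2C(C)C(=O)N(C)C | intermediate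
14 | (6S)-hydroxymethyl aldehyde (C8–CH(CH2OH)–CHO) | C=C1C[C@]2([C@@H](CO)C=O)C[C@H]1C(=O)C[C@H]2C(C)C(=O)N(C)C | intermediate
15 | TBS ether of 14 | C=C1C[C@]2([C@@H](CO[Si](C)(C)C(C)(C)C)C=O)C[C@H]1C(=O)C[C@H]2C(C)C(=O)N(C)C | intermediate
16 | (Z)-enoate: C8–CH(CH2OTBS)–CH=C(CH3)CO2CH3, ester cis to C6; C12 ketone | C=C1C[C@]2([C@@H](CO[Si](C)(C)C(C)(C)C)/C=C(/C)C(=O)OC)C[C@H]1C(=O)C[C@H]2C(C)C(=O)N(C)C | intermediate
17 | C12 ethylene ketal of 16 | C=C1C[C@]2([C@@H](CO[Si](C)(C)C(C)(C)C)/C=C(/C)C(=O)OC)C[C@H]1C1(OCCO1)C[C@H]2C(C)C(=O)N(C)C | intermediate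
18 | keteniminium triflate, C10(CH3)=C=N+Me2 on C9 (not isolated) | C=C1C[C@]2([C@@H](CO[Si](C)(C)C(C)(C)C)/C=C(/C)C(=O)OC)C[C@H]1C1(OCCO1)C[C@H]2C(C)=C=[N+](C)C.[O-]S(=O)(=O)C(F)(F)F | intermediate
19 | cyclobuteniminium triflate (not isolated; one C10 epimer drawn) | C=C1C[C@]2([C@@H](CO[Si](C)(C)C(C)(C)C)/C=C(/C)C(=O)OC)C[C@H]1C1(OCCO1)C[C@H]2[C@]1(C)C=CC1=[N+](C)C.[O-]S(=O)(=O)C(F)(F)F | intermediate
20 | cyclobutenone: 4-methylcyclobut-2-en-1-one joined to C9 through its C4 (= C10); one C10 epimer drawn | C=C1C[C@]2([C@@H](CO[Si](C)(C)C(C)(C)C)/C=C(/C)C(=O)OC)C[C@H]1C1(OCCO1)C[C@H]2[C@]1(C)C=CC1=O | intermediate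
21 | 3-(4-methoxybenzyloxy)-2-methylcyclobutan-1-one joined to C9 through C10; PMBO trans to C9 (one C10 epimer drawn) | C=C1C[C@]2([C@@H](CO[Si](C)(C)C(C)(C)C)/C=C(/C)C(=O)OC)C[C@H]1C1(OCCO1)C[C@H]2[C@]1(C)[C@@H](OCc2ccc(OC)cc2)CC1=O | intermediate
22 | cyclobutenyl triflate of 21 (C1(OTf)=C2) | C=C1C[C@]2([C@@H](CO[Si](C)(C)C(C)(C)C)/C=C(/C)C(=O)OC)C[C@H]1C1(OCCO1)C[C@H]2[C@]1(C)[C@@H](OCc2ccc(OC)cc2)C=C1OS(=O)(=O)C(F)(F)F | intermediate
23 | cyclobutene: trans-3-(4-methoxybenzyloxy)-4-methylcyclobut-1-ene joined to C9 through C10 | C=C1C[C@]2([C@@H](CO[Si](C)(C)C(C)(C)C)/C=C(/C)C(=O)OC)C[C@H]1C1(OCCO1)C[C@H]2[C@]1(C)[C@@H](OCc2ccc(OC)cc2)C=C1 | intermediate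
24 | (1E,3E)-1-(4-methoxybenzyloxy)-4-methylbuta-1,3-dien-4-yl diene on C9, C20 inside (not isolated) | C=C1C[C@]2([C@@H](CO[Si](C)(C)C(C)(C)C)/C=C(/C)C(=O)OC)C[C@H]1C1(OCCO1)C[C@H]2/C(C)=C/C=C/OCc1ccc(OC)cc1 | intermediate
25 | tetracycle: ring A C1=C2, 3β-OPMB, 4β-CH3, 4α-CO2CH3, 6β-CH2OTBS, C12 ketal | C=C1C[C@]23C[C@H]1C1(OCCO1)C[C@H]2[C@]1(C)C=C[C@H](OCc2ccc(OC)cc2)[C@@](C)(C(=O)OC)[C@H]1[C@@H]3CO[Si](C)(C)C(C)(C)C | intermediate
26 | allylic alcohol (3β-OH, C1=C2) | C=C1C[C@]23C[C@H]1C1(OCCO1)C[C@H]2[C@]1(C)C=C[C@H](O)[C@@](C)(C(=O)OC)[C@H]1[C@@H]3CO[Si](C)(C)C(C)(C)C | intermediate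
27 | enone (C3=O, C1=C2) | C=C1C[C@]23C[C@H]1C1(OCCO1)C[C@H]2[C@]1(C)C=CC(=O)[C@@](C)(C(=O)OC)[C@H]1[C@@H]3CO[Si](C)(C)C(C)(C)C | intermediate
28 | saturated 3-ketone | C=C1C[C@]23C[C@H]1C1(OCCO1)C[C@H]2[C@]1(C)CCC(=O)[C@@](C)(C(=O)OC)[C@H]1[C@@H]3CO[Si](C)(C)C(C)(C)C | intermediate
29 | primary alcohol (C7–OH) | C=C1C[C@]23C[C@H]1C1(OCCO1)C[C@H]2[C@]1(C)CCC(=O)[C@@](C)(C(=O)OC)[C@H]1[C@@H]3CO | intermediate
30 | C7 aldehyde (not isolated) | C=C1C[C@]23C[C@H]1C1(OCCO1)C[C@H]2[C@]1(C)CCC(=O)[C@@](C)(C(=O)OC)[C@H]1[C@@H]3C=O | intermediate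
31 | C7 acid, 3-ketone, C19 methyl ester, C12 ketal | C=C1C[C@]23C[C@H]1C1(OCCO1)C[C@H]2[C@]1(C)CCC(=O)[C@@](C)(C(=O)OC)[C@H]1[C@@H]3C(=O)O | intermediate
32 | 3β-hydroxy C7 acid, C19 methyl ester, C12 ketal | C=C1C[C@]23C[C@H]1C1(OCCO1)C[C@H]2[C@]1(C)CC[C@H](O)[C@@](C)(C(=O)OC)[C@H]1[C@@H]3C(=O)O | intermediate
33 | 3β-hydroxy 7,19-diacid, C12 ketal (not isolated) | C=C1C[C@]23C[C@H]1C1(OCCO1)C[C@H]2[C@]1(C)CC[C@H](O)[C@@](C)(C(=O)O)[C@H]1[C@@H]3C(=O)O | intermediate
34 | CNP0197851.1 (3β-hydroxy-12-oxo C20 gibberellin 7,19-diacid) | C=C1C[C@]23C[C@H]1C(=O)C[C@H]2[C@]1(C)CC[C@H](O)[C@@](C)(C(=O)O)[C@H]1[C@@H]3C(=O)O | target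

**Step count and risks**

Total step count: 24. Longest linear sequence: 24 steps (fully linear from 1; compounds 2, 4 and 10 and all reagents are commercial).

Steps most likely to fail:

1. Step 17 (key step). The cycloaddition may proceed through the tether-endo arrangement and give the cis A/B fusion, or on the other diene face relative to C9; a [1,5]-hydrogen shift from the inside C20 methyl may also consume the diene before it cyclises. Fallback: starting from cyclobutene 23, oxidative removal of the PMB group (DDQ, wet CH2Cl2, 0 °C) should give the trans-cyclobutenol F1. Its potassium alkoxide (KH, 18-crown-6, THF, −78 → 0 °C) should open well below room temperature (oxyanion-accelerated electrocyclic opening, oxygen again outward) to a dienolate. This should close ring B by intramolecular vinylogous Michael addition of C10 to C5 of the enoate, and ring A by aldol addition of the resulting ester enolate (C4) to the C3 aldehyde. Protonation brings the route back at allylic alcohol 26; should the C3-epimeric allylic alcohol F2 form instead, step 19 oxidises it to the same enone 27.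

2. Step 13. Amide activation may be incomplete or unselective (competing attack of Tf2O on the ketal or ester oxygen), and the keteniminium ion may oligomerise with acetylene instead of undergoing a clean [2+2] addition. Fallback: starting from amide 17, chemoselective reduction with Cp2Zr(H)Cl should give the aldehyde F3, and Pinnick oxidation (NaClO2, NaH2PO4, 2-methylbut-2-ene) the carboxylic acid F4. 1-Chloro-N,N,2-trimethylprop-1-en-1-amine should convert it under neutral conditions into the acid chloride F5, and Et3N should release the ketene F6, which is trapped in situ by ethoxyacetylene ([2+2] cycloaddition) as the 3-ethoxycyclobutenone F7. Luche reduction (NaBH4, CeCl3) should give the cyclobutenol F8, and dilute aqueous acid should convert this into cyclobutenone 20, where the route is rejoined.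

3. Step 15. The cyclobutanone enolate may expel the β-alkoxide (retro-oxa-Michael) faster than it is triflated, which would return the cyclobutenone or scramble the C3 configuration. Fallback: starting from ketone 21, NaBH4 (MeOH, 0 °C) should give the cyclobutanol F9, and syn-dehydration with methyl N-(triethylammoniosulfonyl)carbamate (toluene, 50 °C) can only take place toward C2, so it should deliver cyclobutene 23 directly, bypassing steps 15 and 16.

Further compounds

F1 | step 17 | trans-cyclobutenol (23 with OH in place of OPMB) | C=C1C[C@]2([C@@H](CO[Si](C)(C)C(C)(C)C)/C=C(/C)C(=O)OC)C[C@H]1C1(OCCO1)C[C@H]2[C@]1(C)[C@@H](O)C=C1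
F2 | step 17 | C3-epimeric allylic alcohol (3α-OH epimer of 26) | C=C1C[C@]23C[C@H]1C1(OCCO1)C[C@H]2[C@]1(C)C=C[C@@H](O)[C@@](C)(C(=O)OC)[C@H]1[C@@H]3CO[Si](C)(C)C(C)(C)C
F3 | step 13 | aldehyde (17 with CHO in place of CONMe2) | C=C1C[C@]2([C@@H](CO[Si](C)(C)C(C)(C)C)/C=C(/C)C(=O)OC)C[C@H]1C1(OCCO1)C[C@H]2C(C)C=O
F4 | step 13 | carboxylic acid | C=C1C[C@]2([C@@H](CO[Si](C)(C)C(C)(C)C)/C=C(/C)C(=O)OC)C[C@H]1C1(OCCO1)C[C@H]2C(C)C(=O)O
F5 | step 13 | acid chloride | C=C1C[C@]2([C@@H](CO[Si](C)(C)C(C)(C)C)/C=C(/C)C(=O)OC)C[C@H]1C1(OCCO1)C[C@H]2C(C)C(=O)Cl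
F6 | step 13 | ketene, C10(CH3)=C=O on C9 | C=C1C[C@]2([C@@H](CO[Si](C)(C)C(C)(C)C)/C=C(/C)C(=O)OC)C[C@H]1C1(OCCO1)C[C@H]2C(C)=C=O
F7 | step 13 | 3-ethoxy-4-methylcyclobut-2-en-1-one joined to C9 through C10 (C10 epimers) | C=C1C[C@]2([C@@H](CO[Si](C)(C)C(C)(C)C)/C=C(/C)C(=O)OC)C[C@H]1C1(OCCO1)C[C@H]2C1(C)C(=O)C=C1OCC
F8 | step 13 | 3-ethoxy-4-methylcyclobut-2-en-1-ol joined to C9 through C10 (epimers) | C=C1C[C@]2([C@@H](CO[Si](C)(C)C(C)(C)C)/C=C(/C)C(=O)OC)C[C@H]1C1(OCCO1)C[C@H]2C1(C)C(O)C=C1OCC
F9 | step 15 | cyclobutanol (21 with CHOH in place of C=O; carbinol epimers) | C=C1C[C@]2([C@@H](CO[Si](C)(C)C(C)(C)C)/C=C(/C)C(=O)OC)C[C@H]1C1(OCCO1)C[C@H]2[C@]1(C)[C@@H](OCc2ccc(OC)cc2)CC1O
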